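## Analysis of the target

The target is a linear triad of three six-membered carbocycles joined by two methylene bridges. Ring A is a non-aromatic, enolised β-triketone (2-butanoyl-3,5-dihydroxy-6,6-dimethylcyclohexa-2,4-dien-1-one) with a quaternary CMe2 carbon. Ring B is a butanoylphloroglucinol with all three carbon positions substituted: b1 carries the bridge to ring C, b3 the bridge to ring A, b5 the butanoyl group, and b2, b4 and b6 carry OH. Ring C is a butanoyl(methyl)phloroglucinol: c1 bridge carbon, c2 C–OH, c3 C–CH3, c4 C–OH, c5 C–butanoyl, c6 C–OH.

There is no stereocentre, since the only sp3 ring carbon bears two identical methyl groups. Every selectivity question is therefore one of regiochemistry and chemoselectivity. The sensitive elements are the eight phenolic or enolic hydroxyls (oxidation in base), the ring A triketone (retro-Claisen deacylation) and the two diarylmethane bridges between very electron-rich rings. These bridges can be cut and re-formed by strong acid or hot base, which scrambles them.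

The difficulty is that three different hexasubstituted rings must be joined in a fixed order through two different bridges on ring B. One-carbon couplings of two nucleophilic phloroglucinols tend to give symmetrical by-products.

The strategy rests on ring C. Its carbons alternate oxygen and carbon substituents, so c1–c4 correspond to a 1,1,3-trioxygenated four-carbon diene carrying the methyl group and the bridge arm. Carbons c5 and c6 correspond to a two-carbon alkyne that carries the butanoyl group and an alkoxy group.

## Retrosynthetic reasoning

**Bridge between rings A and B.** The bond between the bridging methylene and b3 is cut last. The bridges are the most labile part of the molecule, and ring A tolerates neither Lewis acids nor ether cleavage. This gives the bis-butanoyl diarylmethane 19, in which b3 is the only unsubstituted ring carbon, and the aminomethylated ring A 23, which carries the bridge carbon as a latent exocyclic methylene. The forward step must release that methylene under conditions that leave the b1–CH2–c1 bridge alone.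

**Ring A.** Compound 23 is cut at its C–N bond to the butanoyl gem-dimethyl triketone 22. Compound 22 is cut at both C–CH3 bonds to the aromatic ketone 21, and 21 at the aryl–acyl bond to 20 and 11. Ring A is bought cheaply by classical chemistry so that the effort of the route goes into the bridged B–C unit.

**Butanoyl group of ring B.** In 19 the aryl–carbonyl bond at b5 is cut, giving the hexaphenol 18 and 11. The cut is made here because ring C of 18 has no free carbon, and ring B of 18 has a mirror plane through b1 and b4. Its two free carbons are therefore equivalent and the acylation can give only one constitution. The first acyl group also slows a second acylation.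

**Ether cleavage.** Compound 18 comes from the tetra-ether 17 by cutting three O–CH3 bonds on ring B and the O–ethyl bond at c6. The methyl ethers keep ring B inert through the enolate and silylation chemistry. The ethyl ether is the residue of the ynol ether that the ring construction needs.

**Ring C (key disconnection).** In 17 the bonds c1–c6 and c4–c5 are cut. These two cuts split the ring into a four-carbon unit and a two-carbon unit. The four-carbon unit (c1–c4, oxygen on c2 and c4, methyl on c3, bridge arm on c1) is the bis-silyl dienol ether 10 of a β-keto ester. The two-carbon unit (butanoyl on c5, oxygen on c6) is the alkoxy ynone 15. The gain is twofold. Ring C is formed with all six substituents in place, so no aromatic substitution on it is needed. The b1–CH2–c1 bridge is an ordinary chain carbon of 10, so this unsymmetrical bridge is made without a one-carbon coupling. The forward reaction must join the diene terminus to the oxygen-bearing alkyne carbon and then aromatise by expelling the ester alkoxy group.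

**Ynone.** Compound 15 is cut between the carbonyl carbon and the alkyne to the acetylide 14 (from 13) and the N-methoxy-N-methyl amide 12 (from 11). The amide is chosen so that the acetylide adds only once.

**Diene.** Compound 10 is cut at its two O–Si bonds, through the mono-silyl enol ether 9, to the β-keto ester 8. Compound 8 is cut between C2 and C3 to the acyl imidazolide 7 of acid 4 and the half-ester salt 6 (from 5). Acid 4 goes back through the cinnamic acid 3 to 1 and 2. The aldehyde carbon of 1 becomes the bridge, the two carbons from 2 become c1 and c2, and 6 supplies c3, its methyl group and c4.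

## Alternatives that were turned down

**Alternative 1:** Ring B is made last. It is unfolded at the bond between a bridge-bearing carbon and the neighbouring C–OH carbon to a 3,5-dioxo ester stored as the 4-hydroxy-2-pyrone A2. In A2, ring C hangs on pyrone C3 through its methylene and ring A sits at the end of a two-carbon chain on C6.
- Forward key step: alkoxide opens the lactone, and the chain methylene next to the new ketone attacks the ester carbon in a Claisen condensation to give A1, the target without the ring B butanoyl group.
- For: both bridges are made as ordinary C–C bonds well before the ring closure. No one-carbon coupling of two nucleophilic rings is needed, so symmetrical by-products and bridge scrambling are avoided. On this point the alternative is stronger than the chosen route, whose last step is still a one-carbon coupling, though a directed one.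
- Against: A2 contains the ring A triketone and the ring C acylphloroglucinol, with many acidic sites competing for the alkoxide. The opened tricarbonyl chain can close by aldol addition instead of Claisen condensation, giving a different arene. Assembling A2 (benzylation of a pyrone at C3 and attachment of ring A through a two-carbon tether) is long. A1 still needs a Friedel–Crafts butanoylation on the complete triad, the most labile compound of the sequence.
- Comparison: the chosen strategy places its uncertain step early, on a two-ring fragment made from simple materials, and takes ring A from two classical steps.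

**Alternative 2:** Ring B is built from the cyclohexadiene A4, which carries masked ring C on its methylene arm, and the ynone 15.
- Forward key step: a [4+2] addition gives a bicyclo[2.2.2]octadiene, which expels its saturated two-carbon bridge as a gaseous alkene on heating (Alder–Rickert) to give A3.
- For: ring B appears with its butanoyl group in place and with exactly one free carbon for the later bridge to ring A, so no Friedel–Crafts reaction on ring B is needed. Here the alternative is stronger. The cyclic diene is locked s-cis, and the retro-cycloaddition makes aromatisation irreversible. It uses the same ynone as the chosen route.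
- Against: the diene terminus that must bond to the ethoxy-bearing alkyne carbon is the fully substituted one carrying the arylmethyl arm, so two fully substituted carbons must join in a bicyclic transition state. The extrusion needs temperatures at which the ynol ether and the silyl dienol ether are at risk. Ring C arrives without its butanoyl group, so the later acylation must distinguish the single free carbon of ring C from the free, activated carbon of ring B. Five ethers must then be cleaved.
- Comparison: the chosen route delivers ring C complete with methyl, butanoyl and three oxygens. Its late acylation falls on a ring whose two free carbons are equivalent.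

**Alternative 3:** Ring A is assembled from the cyclobutenone A6 and the silyl ynol ether A7.
- Forward key step: on heating, A6 opens to a vinylketene, adds A7, and the adduct opens and closes again to a six-membered ring. The gem-dimethyl carbon prevents the usual tautomerisation to a phenol, so the cascade stops at the dienone A5.
- For: this forms three bonds and creates the dearomatised, quaternary ring A with full positional control. That is stronger than the chosen route, which obtains ring A by a C-methylation of 21 known to give mixtures. The A–B bridge is fixed from the start.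
- Against: A5 has none of the three butanoyl groups and no ring C. C-acylation of ring A, acylation of ring B, a one-carbon coupling to a ring C monomer and differentiated removal of ethyl, silyl and methyl ethers all remain. A6 itself takes several steps, and linear 2,4-cyclohexadienones dimerise readily.
- Comparison: the chosen route completes the most heavily substituted aromatic ring in one operation and makes ring A in two short steps, so it is shorter overall.

Key step: step 9

Remarks on the chemistry:
- Ring A is written in the tautomer of the target SMILES; its enol forms interconvert and are treated as one compound.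
- Compounds 9 and 10 are drawn as the expected major geometric isomers. Other isomers would converge on the same arene.
- Compounds 6 and 8 are racemic and 16 is a diastereomer mixture. These stereocentres do not appear in the target.

## Route

Step 1
Reactants: 1 2,4,6-trimethoxybenzaldehyde; 2 malonic acid
Product: 3 (2E)-3-(2,4,6-trimethoxyphenyl)prop-2-enoic acid
Conditions: pyridine, piperidine (cat.), 90 °C
Reagents that add atoms: none
Why: Knoevenagel–Doebner condensation; the alkylidene malonic acid decarboxylates in hot pyridine to the E acid, and the electron-rich, hindered aldehyde is a standard substrate for this reaction.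

Step 2
Reactants: 3 (2E)-3-(2,4,6-trimethoxyphenyl)prop-2-enoic acid
Product: 4 3-(2,4,6-trimethoxyphenyl)propanoic acid
Conditions: H2 (1 atm), 10% Pd/C, EtOAc–MeOH, 20 °C
Reagents that add atoms: none
Why: Catalytic hydrogenation of the conjugated alkene; aryl methyl ethers and the acid are inert under these conditions.

Step 3
Reactants: 5 dimethyl 2-methylpropanedioate
Product: 6 potassium 3-methoxy-2-methyl-3-oxopropanoate
Conditions: KOH (1.0 equiv), MeOH, 0 → 20 °C
Reagents that add atoms: potassium hydroxide, [K+].[OH-]
Why: Mono-saponification of a malonic diester; the carboxylate formed first deactivates the second ester, so one equivalent of hydroxide should stop at the half-ester salt.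

Step 4
Reactants: 4 3-(2,4,6-trimethoxyphenyl)propanoic acid; 6 potassium 3-methoxy-2-methyl-3-oxopropanoate
Product: 8 methyl 2-methyl-3-oxo-5-(2,4,6-trimethoxyphenyl)pentanoate, via acyl imidazolide 7 (not isolated)
Conditions: 1,1'-carbonyldiimidazole, THF, 20 °C; then 6, MgCl2, Et3N, MeCN, 20 → 40 °C; 1 M HCl work-up
Reagents that add atoms: none
Why: Decarboxylative Claisen condensation of a magnesium malonate half-ester with an acyl imidazolide; the magnesium chelate is C-acylated and loses CO2 to give the 2-methyl β-keto ester under nearly neutral conditions that spare the electron-rich arene.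

Step 5
Reactants: 8 methyl 2-methyl-3-oxo-5-(2,4,6-trimethoxyphenyl)pentanoate
Product: 9 methyl (2Z)-2-methyl-5-(2,4,6-trimethoxyphenyl)-3-(trimethylsilyloxy)pent-2-enoate
Conditions: Me3SiCl, Et3N, toluene, 20 °C, 48–72 h; filtration under argon
Reagents that add atoms: chlorotrimethylsilane, C[Si](C)(C)Cl
Why: O-silylation of the enol of a β-keto ester, the usual first stage of 1-alkoxy-1,3-bis(silyloxy)diene synthesis; 2-alkyl β-keto esters react more slowly but in the same way.

Step 6
Reactants: 9 methyl (2Z)-2-methyl-5-(2,4,6-trimethoxyphenyl)-3-(trimethylsilyloxy)pent-2-enoate
Product: 10 (1E,3Z)-1-methoxy-2-methyl-1,3-bis(trimethylsilyloxy)-5-(2,4,6-trimethoxyphenyl)penta-1,3-diene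
Conditions: LiN(i-Pr)2, THF, −78 °C; Me3SiCl, −78 → 20 °C; pentane, filtration under argon, used crude
Reagents that add atoms: chlorotrimethylsilane, C[Si](C)(C)Cl
Why: Kinetic γ-deprotonation of the β-silyloxy enoate at C4 gives the extended ester dienolate, which is silylated on oxygen; this is the standard second stage of the diene synthesis and tolerates 2- and 4-alkyl groups.

Step 7
Reactants: 11 butanoyl chloride
Product: 12 N-methoxy-N-methylbutanamide
Conditions: MeNH(OMe)·HCl, pyridine, CH2Cl2, 0 → 20 °C
Reagents that add atoms: N,O-dimethylhydroxylamine hydrochloride, CNOC.Cl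
Why: Acylation of the hydroxylamine nitrogen by the acid chloride gives the Weinreb amide.

Step 8
Reactants: 13 ethoxyethyne; 12 N-methoxy-N-methylbutanamide
Product: 15 1-ethoxyhex-1-yn-3-one, via lithium ethoxyacetylide 14 (not isolated)
Conditions: n-BuLi, THF, −78 °C; then 12, −78 → 0 °C; cold aq. NH4Cl
Reagents that add atoms: none
Why: Weinreb ketone synthesis; the chelated tetrahedral adduct prevents a second addition, and the mild, nearly neutral quench releases the ynone without hydrating the ynol ether.

Step 9
Reactants: 10 (1E,3Z)-1-methoxy-2-methyl-1,3-bis(trimethylsilyloxy)-5-(2,4,6-trimethoxyphenyl)penta-1,3-diene; 15 1-ethoxyhex-1-yn-3-one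
Product: 17 1-[2-ethoxy-4,6-dihydroxy-5-methyl-3-[(2,4,6-trimethoxyphenyl)methyl]phenyl]butan-1-one, via cyclohexadiene cycloadduct 16 (not isolated)
Conditions: 15 (1.5 equiv), toluene (1 M), 100 °C, sealed tube; then 1 M HCl, THF, 20 °C
Reagents that add atoms: none
Why: The reaction is a Diels–Alder addition with aromatisation, the known route from 1-alkoxy-1,3-bis(silyloxy)dienes and acetylenic ketones or esters to resorcinols; the alkyne here carries an ethoxy group, a variant of the partner not yet tried, so the arene emerges with oxygen on c2, c4 and c6. The electron-rich terminus C4 of 10 (future c1) bonds to the ethoxy-bearing alkyne carbon of 15 (c6) and the ketene acetal carbon C1 (c4) bonds to the alkyne carbon next to the carbonyl (c5); ring C is thus closed in an intermolecular [4+2] mode which, if bond formation is stepwise, amounts to a Mukaiyama–Michael addition followed by 6-exo-trig attack of the allenolate carbon on the silyloxy-oxocarbenium carbon. Cycloadduct 16 is a 1,4-cyclohexadiene whose sp3 carbon c4 carries methoxy and silyloxy and whose sp3 carbon c1 carries hydrogen, so 1,4-elimination of methanol, completed by the acid work-up that also removes both silyl groups, should give the phenol 17. No stereocentre is created in the product, because the two stereocentres of 16 vanish on aromatisation. Three selectivities are needed: orientation, periselectivity and the direction of aromatisation. Orientation follows from matched polarisation, since the ethoxy donor and the acyl acceptor both make c6 the electrophilic and c5 the nucleophilic alkyne carbon, while the diene is most nucleophilic at C4. The methyl group on C2 of 10 means that the competing [3+3] closure through C2 onto the ketone would give a quaternary carbon that cannot aromatise and can revert, whereas the [4+2] adduct is removed irreversibly, and heating without a Lewis acid keeps C1 a silyl ketene acetal until the second bond has formed. Only c4 carries a leaving group on sp3 carbon, so the ethoxy group on c6 stays.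

Step 10
Reactants: 17 1-[2-ethoxy-4,6-dihydroxy-5-methyl-3-[(2,4,6-trimethoxyphenyl)methyl]phenyl]butan-1-one
Product: 18 1-[2,4,6-trihydroxy-3-methyl-5-[(2,4,6-trihydroxyphenyl)methyl]phenyl]butan-1-one
Conditions: BBr3 (8 equiv), CH2Cl2, −78 → 20 °C; ice-water quench at 0 °C
Reagents that add atoms: none
Why: Lewis-acid ether cleavage; each ether oxygen binds boron and bromide attacks the alkyl carbon, and the ethyl ether ortho to the ketone is helped by chelation. Coordination of excess BBr3 to the ether oxygens lowers the electron density of ring B and should protect the bridge from ipso protonation.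

Step 11
Reactants: 18 1-[2,4,6-trihydroxy-3-methyl-5-[(2,4,6-trihydroxyphenyl)methyl]phenyl]butan-1-one; 11 butanoyl chloride
Product: 19 1-[3-[(3-butanoyl-2,4,6-trihydroxyphenyl)methyl]-2,4,6-trihydroxy-5-methylphenyl]butan-1-one
Conditions: 11 (1.1 equiv), AlCl3 (6 equiv), PhNO2–CH2Cl2, 0 → 40 °C; ice, 1 M HCl
Reagents that add atoms: none
Why: Friedel–Crafts acylation of a phloroglucinol nucleus; ring C has no free carbon and the two free carbons of ring B are equivalent, so only one constitution can form, and the new acyl group deactivates ring B towards a second acylation. Any aryl butanoate formed on oxygen should transfer its acyl group to carbon under the same conditions (Fries rearrangement).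

Step 12
Reactants: 20 benzene-1,3,5-triol; 11 butanoyl chloride
Product: 21 1-(2,4,6-trihydroxyphenyl)butan-1-one
Conditions: AlCl3 (3.5 equiv), PhNO2–CH2Cl2, 0 → 20 °C; ice, 1 M HCl
Reagents that add atoms: none
Why: Classical Friedel–Crafts mono-acylation of phloroglucinol; the first acyl group deactivates the ring towards further acylation.

Step 13
Reactants: 21 1-(2,4,6-trihydroxyphenyl)butan-1-one
Product: 22 2-butanoyl-3,5-dihydroxy-6,6-dimethylcyclohexa-2,4-dien-1-one
Conditions: NaOMe (3 equiv), MeI (2.2 equiv), MeOH, 0 → 20 °C; aq. HCl; chromatography
Reagents that add atoms: iodomethane, CI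
Why: Dearomative C-methylation of an acylphloroglucinolate; the second methyl enters at the carbon already methylated and gives the non-aromatic gem-dimethyl triketone. This is the established, moderately selective access to acylfilicinic acids, and 22 is separated from under- and over-methylated material.

Step 14
Reactants: 22 2-butanoyl-3,5-dihydroxy-6,6-dimethylcyclohexa-2,4-dien-1-one
Product: 23 2-butanoyl-4-[(dimethylamino)methyl]-3,5-dihydroxy-6,6-dimethylcyclohexa-2,4-dien-1-one
Conditions: CH2(NMe2)2 (1.1 equiv), CH2Cl2, 0 → 20 °C; the inner salt is collected by filtration
Reagents that add atoms: bis(dimethylamino)methane, CN(C)CN(C)C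
Why: Mannich aminomethylation at the only free ring carbon of the acidic cyclic triketone; the acid protonates the aminal to the iminium ion, which is trapped by the enolate. No free one-carbon aldehyde is present, which should suppress formation of the symmetrical methylene-bridged dimer.

Step 15
Reactants: 19 1-[3-[(3-butanoyl-2,4,6-trihydroxyphenyl)methyl]-2,4,6-trihydroxy-5-methylphenyl]butan-1-one; 23 2-butanoyl-4-[(dimethylamino)methyl]-3,5-dihydroxy-6,6-dimethylcyclohexa-2,4-dien-1-one
Product: 24 2-butanoyl-4-[[3-butanoyl-5-[(3-butanoyl-2,4,6-trihydroxy-5-methylphenyl)methyl]-2,4,6-trihydroxyphenyl]methyl]-3,5-dihydroxy-6,6-dimethylcyclohexa-2,4-dien-1-one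
Conditions: 23 (1.3 equiv), AcOH (2 equiv), degassed 1,4-dioxane, 60 °C, argon
Reagents that add atoms: none
Why: The Mannich base loses dimethylamine to give the exocyclic methylene triketone, a quinone-methide-like Michael acceptor, which is attacked by b3, the only free nucleophilic carbon of 19 (Friedel–Crafts-type Michael addition). Release of alkylidene triketones from their amine adducts and capture by acylphloroglucinols is an established way to build such bridges, and directing the bridge carbon through one partner avoids a statistical three-component coupling.

## Compound list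

1 | 2,4,6-trimethoxybenzaldehyde | COc1cc(OC)c(C=O)c(OC)c1 | starting material
2 | malonic acid (propanedioic acid) | OC(=O)CC(=O)O | starting material
3 | (2E)-3-(2,4,6-trimethoxyphenyl)prop-2-enoic acid | COc1cc(OC)c(/C=C/C(=O)O)c(OC)c1 | intermediate
4 | 3-(2,4,6-trimethoxyphenyl)propanoic acid | COc1cc(OC)c(CCC(=O)O)c(OC)c1 | intermediate
5 | dimethyl 2-methylpropanedioate (dimethyl methylmalonate) | COC(=O)C(C)C(=O)OC | starting material
6 | potassium 3-methoxy-2-methyl-3-oxopropanoate (racemic) | COC(=O)C(C)C(=O)[O-].[K+] | intermediate
7 | 1-(imidazol-1-yl)-3-(2,4,6-trimethoxyphenyl)propan-1-one | COc1cc(OC)c(CCC(=O)n2ccnc2)c(OC)c1 | intermediate (not isolated)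
8 | methyl 2-methyl-3-oxo-5-(2,4,6-trimethoxyphenyl)pentanoate (racemic) | COC(=O)C(C)C(=O)CCc1c(OC)cc(OC)cc1OC | intermediate
9 | methyl (2Z)-2-methyl-5-(2,4,6-trimethoxyphenyl)-3-(trimethylsilyloxy)pent-2-enoate | COC(=O)/C(C)=C(\O[Si](C)(C)C)CCc1c(OC)cc(OC)cc1OC | intermediate
10 | (1E,3Z)-1-methoxy-2-methyl-1,3-bis(trimethylsilyloxy)-5-(2,4,6-trimethoxyphenyl)penta-1,3-diene | CO\C(O[Si](C)(C)C)=C(C)/C(O[Si](C)(C)C)=C/Cc1c(OC)cc(OC)cc1OC | intermediate
11 | butanoyl chloride | CCCC(=O)Cl | starting material
12 | N-methoxy-N-methylbutanamide | CCCC(=O)N(C)OC | intermediate
13 | ethoxyethyne (ethoxyacetylene) | C#COCC | starting material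
14 | lithium ethoxyacetylide | [Li]C#COCC | intermediate (not isolated)
15 | 1-ethoxyhex-1-yn-3-one | CCCC(=O)C#COCC | intermediate
16 | 1-[2-ethoxy-6-methoxy-5-methyl-3-[(2,4,6-trimethoxyphenyl)methyl]-4,6-bis(trimethylsilyloxy)cyclohexa-1,4-dien-1-yl]butan-1-one (diastereomer mixture) | CCCC(=O)C1=C(OCC)C(Cc2c(OC)cc(OC)cc2OC)C(O[Si](C)(C)C)=C(C)C1(OC)O[Si](C)(C)C | intermediate (not isolated)
17 | 1-[2-ethoxy-4,6-dihydroxy-5-methyl-3-[(2,4,6-trimethoxyphenyl)methyl]phenyl]butan-1-one | CCCC(=O)c1c(O)c(C)c(O)c(Cc2c(OC)cc(OC)cc2OC)c1OCC | intermediate
18 | 1-[2,4,6-trihydroxy-3-methyl-5-[(2,4,6-trihydroxyphenyl)methyl]phenyl]butan-1-one | CCCC(=O)c1c(O)c(C)c(O)c(Cc2c(O)cc(O)cc2O)c1O | intermediate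
19 | 1-[3-[(3-butanoyl-2,4,6-trihydroxyphenyl)methyl]-2,4,6-trihydroxy-5-methylphenyl]butan-1-one | CCCC(=O)c1c(O)c(C)c(O)c(Cc2c(O)cc(O)c(C(=O)CCC)c2O)c1O | intermediate
20 | benzene-1,3,5-triol (phloroglucinol) | Oc1cc(O)cc(O)c1 | starting material
21 | 1-(2,4,6-trihydroxyphenyl)butan-1-one | CCCC(=O)c1c(O)cc(O)cc1O | intermediate
22 | 2-butanoyl-3,5-dihydroxy-6,6-dimethylcyclohexa-2,4-dien-1-one (butanoylfilicinic acid) | CCCC(=O)C1=C(O)C=C(O)C(C)(C)C1=O | intermediate
23 | 2-butanoyl-4-[(dimethylamino)methyl]-3,5-dihydroxy-6,6-dimethylcyclohexa-2,4-dien-1-one | CCCC(=O)C1=C(O)C(CN(C)C)=C(O)C(C)(C)C1=O | intermediate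
24 | 2-butanoyl-4-[[3-butanoyl-5-[(3-butanoyl-2,4,6-trihydroxy-5-methylphenyl)methyl]-2,4,6-trihydroxyphenyl]methyl]-3,5-dihydroxy-6,6-dimethylcyclohexa-2,4-dien-1-one | CCCC(=O)C1=C(O)C(Cc2c(O)c(Cc3c(O)c(C)c(O)c(C(=O)CCC)c3O)c(O)c(C(=O)CCC)c2O)=C(O)C(C)(C)C1=O | target

## Step count and risks

Total step count: 15. Longest linear sequence: 9 steps (1, 2, 4, 5, 6, 9, 10, 11, 15).

**Step 9 (key step).** The most likely failure is a sluggish cycloaddition. The ethoxy donor lowers the electrophilicity of the ynone, and the diene is substituted at C2 and C4. At the temperature then required the diene may decompose by silyl migration or adventitious hydrolysis. The ketene acetal double bond may add [2+2] to the alkyne, or the sequence may stop at the open-chain Michael stage or close in the [3+3] sense.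

Fallback: ring C is taken from an aromatic building block instead of being built. The sequence sets out from 11 and 20 and returns at 18. 2-Methylbenzene-1,3,5-triol F1 (purchased) is acylated with 11 and AlCl3 to 1-(2,4,6-trihydroxy-3-methylphenyl)butan-1-one F2. Aminomethylation with bis(dimethylamino)methane gives 1-[3-[(dimethylamino)methyl]-2,4,6-trihydroxy-5-methylphenyl]butan-1-one F3. Heating F3 with a fivefold excess of 20 in dioxane releases the ortho-quinone methide, which is captured by 20 to give 18. The excess of 20 suppresses double alkylation.

**Step 10.** The risk is acid-induced cleavage of the diarylmethane bridge by ipso protonation of the very electron-rich ring B (retro-Friedel–Crafts), together with incomplete dealkylation of the flanked ethyl ether.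

Fallback: the order of events is changed so that ring B is deactivated before ether cleavage. The sequence sets out from 17 and returns at 19. Compound 17 is acylated on ring B with 11 and SnCl4 in CH2Cl2 at 0 °C, followed by K2CO3 in MeOH to remove any aryl butanoate, giving 1-[3-[(3-butanoyl-2-ethoxy-4,6-dihydroxy-5-methylphenyl)methyl]-2,4,6-trimethoxyphenyl]butan-1-one F4. BBr3 then cleaves the four ethers of F4, now on an acyl-deactivated ring B, to give 19.

**Step 11.** The risk is Lewis-acid-induced bridge cleavage and scrambling, acylation on oxygen that does not migrate to carbon, and some double acylation of ring B.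

Fallback: Houben–Hoesch acylation, which runs at 0 °C and stops at mono-acylation because the product precipitates as a salt. It sets out from 18 and returns at 19. Compound 18 is treated with butanenitrile, ZnCl2 and HCl gas in Et2O to give 1-[3-[(3-butanoyl-2,4,6-trihydroxy-5-methylphenyl)methyl]-2,4,6-trihydroxyphenyl]butan-1-iminium chloride F5, which is hydrolysed in warm water to 19.

**Step 13.** The risk is under- and over-methylation and some O-methylation, because the mono-, gem-di- and tri-C-methylated compounds form at similar rates.

Fallback: methylation of a substrate with a single free carbon. It sets out from 20 and 11 and returns at 22. Double acylation of 20 gives 1,1'-(2,4,6-trihydroxy-1,3-phenylene)di(butan-1-one) F6. NaOMe and MeI can then methylate only the one remaining ring carbon, giving 2,4-dibutanoyl-3,5-dihydroxy-6,6-dimethylcyclohexa-2,4-dien-1-one F7. Warm 80% H2SO4 removes both acyl groups to give 3,5-dihydroxy-6,6-dimethylcyclohexa-2,4-dien-1-one F8 (filicinic acid). Mono-acylation of F8 with 11 and AlCl3 gives 22.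

**Step 15.** The risk is methylene exchange. Compound 23 can also fragment in the opposite sense, losing the ring A enolate and transferring an aminomethyl group, and the bridge carbon may then be redistributed to give symmetrical products. The amine set free can also promote scrambling of the existing bridge, and the polyphenols can oxidise.

Fallback: the classical three-component coupling, which needs no new compound (F0). It sets out from 19 and 22 and returns at 24. Compounds 19 and 22 are condensed with aqueous formaldehyde in dilute aqueous KOH at 20 °C under argon for a short time and then acidified. Compound 24 is separated chromatographically from the symmetrical by-products.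

## Further compounds

F1 | step 9 | 2-methylbenzene-1,3,5-triol (purchased) | Cc1c(O)cc(O)cc1O
F2 | step 9 | 1-(2,4,6-trihydroxy-3-methylphenyl)butan-1-one | CCCC(=O)c1c(O)c(C)c(O)cc1O
F3 | step 9 | 1-[3-[(dimethylamino)methyl]-2,4,6-trihydroxy-5-methylphenyl]butan-1-one | CCCC(=O)c1c(O)c(C)c(O)c(CN(C)C)c1O
F4 | step 10 | 1-[3-[(3-butanoyl-2-ethoxy-4,6-dihydroxy-5-methylphenyl)methyl]-2,4,6-trimethoxyphenyl]butan-1-one | CCCC(=O)c1c(O)c(C)c(O)c(Cc2c(OC)cc(OC)c(C(=O)CCC)c2OC)c1OCC
F5 | step 11 | 1-[3-[(3-butanoyl-2,4,6-trihydroxy-5-methylphenyl)methyl]-2,4,6-trihydroxyphenyl]butan-1-iminium chloride | CCCC(=[NH2+])c1c(O)cc(O)c(Cc2c(O)c(C)c(O)c(C(=O)CCC)c2O)c1O.[Cl-]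
F6 | step 13 | 1,1'-(2,4,6-trihydroxy-1,3-phenylene)di(butan-1-one) | CCCC(=O)c1c(O)cc(O)c(C(=O)CCC)c1O
F7 | step 13 | 2,4-dibutanoyl-3,5-dihydroxy-6,6-dimethylcyclohexa-2,4-dien-1-one | CCCC(=O)C1=C(O)C(C(=O)CCC)=C(O)C(C)(C)C1=O
F8 | step 13 | 3,5-dihydroxy-6,6-dimethylcyclohexa-2,4-dien-1-one (filicinic acid) | O=C1C=C(O)C=C(O)C1(C)C
F0 | step 15 | none | none
A1 | alternative 1 | 2-butanoyl-4-[[3-[(3-butanoyl-2,4,6-trihydroxy-5-methylphenyl)methyl]-2,4,6-trihydroxyphenyl]methyl]-3,5-dihydroxy-6,6-dimethylcyclohexa-2,4-dien-1-one | CCCC(=O)C1=C(O)C(Cc2c(O)cc(O)c(Cc3c(O)c(C)c(O)c(C(=O)CCC)c3O)c2O)=C(O)C(C)(C)C1=O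
A2 | alternative 1 | 2-butanoyl-4-[2-[5-[(3-butanoyl-2,4,6-trihydroxy-5-methylphenyl)methyl]-4-hydroxy-6-oxopyran-2-yl]ethyl]-3,5-dihydroxy-6,6-dimethylcyclohexa-2,4-dien-1-one | CCCC(=O)C1=C(O)C(CCc2cc(O)c(Cc3c(O)c(C)c(O)c(C(=O)CCC)c3O)c(=O)o2)=C(O)C(C)(C)C1=O
A3 | alternative 2 | 1-[2,6-diethoxy-4-hydroxy-3-[(2,4,6-trimethoxy-3-methylphenyl)methyl]phenyl]butan-1-one | CCCC(=O)c1c(OCC)cc(O)c(Cc2c(OC)cc(OC)c(C)c2OC)c1OCC
A4 | alternative 2 | 2-[[4-ethoxy-2-(trimethylsilyloxy)cyclohexa-1,3-dien-1-yl]methyl]-1,3,5-trimethoxy-4-methylbenzene | CCOC1=CC(O[Si](C)(C)C)=C(Cc2c(OC)cc(OC)c(C)c2OC)CC1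
A5 | alternative 3 | 5-ethoxy-6,6-dimethyl-4-[(2,4,6-trimethoxyphenyl)methyl]-3-[tri(propan-2-yl)silyloxy]cyclohexa-2,4-dien-1-one | CCOC1=C(Cc2c(OC)cc(OC)cc2OC)C(O[Si](C(C)C)(C(C)C)C(C)C)=CC(=O)C1(C)C
A6 | alternative 3 | 3-ethoxy-4,4-dimethyl-2-[(2,4,6-trimethoxyphenyl)methyl]cyclobut-2-en-1-one | CCOC1=C(Cc2c(OC)cc(OC)cc2OC)C(=O)C1(C)C
A7 | alternative 3 | ethynyloxy-tri(propan-2-yl)silane | C#CO[Si](C(C)C)(C(C)C)C(C)C
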